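The rate constants are made up.

Take a row of neighbouring flasks: the same racemate and the same D, with only the charge of G differing.

| setting | alpha | theta | zeta | epsilon | gamma |
|---|---|---|---|---|---|
| J | 0.050 M | 0.050 M | 0.050 M | 0.050 M | 0.050 M |
| D | 0.0300 M | 0.0300 M | 0.0300 M | 0.0300 M | 0.0300 M |
| G | 0.80 mM | 1.5 mM | 3.0 mM | 6.0 mM | 12 mM |
| L | 0.050 M | 0.050 M | 0.050 M | 0.050 M | 0.050 M |
| time | 2.5 h | 2.5 h | 2.5 h | 2.5 h | 2.5 h |

* excess of E over Q at the end for alpha, theta, zeta, epsilon, gamma, in this order
* the course of these numbers from the first flask to the last (rises, then falls / rises all the way / falls, then rises / falls all the way / hardly changes)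

- G is single-handed; J and L are mirror images of each other, charged as a racemate, each of them at the stated concentration
- an excess is the difference of the two amounts in percent of their sum
- "hardly changes" means that all values lie within two and a half points (for a concentration: within two and a half percent of the largest)
- run time (alpha): 2.5 h

G turns into X at 0.079 /min. While it lives, G joins D to J, making E, with 280 /M²/min, and joins D to L, making Q, with 99 /M²/min.

1. Both routes need D and G, so these cancel in the ratio of the two rates. That leaves the selectivity factor s, the first constant over the second: 2.83. With J and L equal at the start, the excess is then the difference of the constants in percent of their sum, 47.8%.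

2. G has a mean life of 12.7 min, shorter than the run of 2.5 h. Each flask therefore gets a catalyst dose of its G charge times that life.

3. Now define the draw N: the combined pull of J and L on D, at their charges, multiplied by the dose. D should fall to e^−N of its charge. In gamma, N is 2.88.

4. First pass for gamma: D consumed is 94.4% of its charge, and 73.9% of that goes to J. Dividing by the charge of J gives the logarithmic loss x = 0.418. For L, the loss y is x over s, 0.148. That leaves J at 65.8% of its own charge and L at 86.2% of its own, with an excess of 42.6%.

5. The weak link is N itself, which held J and L at their charges. Go round once more with the mean of start and end: N becomes 2.46, x becomes 0.474, and y becomes 0.168. I commit to 42.0% for gamma, lower than the starting excess.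

6. In alpha, N is 0.192, far smaller than in gamma, so alpha stays close to the starting excess. I expect the row to fall at each step.

The forecast gave 46.8%, 46.1%, 44.8%, 43.3% and 41.9%, shape falls all the way, holding that “more G simply pushes the same kinetic resolution further along its fixed path”.

The simulation gives 46.8%, 46.1%, 44.9%, 43.3% and 41.9%: the row falls all the way. Against my 42.0%, gamma stands at 41.9%.

    G → X (k1 = 0.079 /min)
    D + G + J → G + E (k2 = 280 /M²/min)
    D + G + L → G + Q (k3 = 99 /M²/min)

Carry N to alpha: D should stand at 82.5% of its charge, and at 2.50 h you find 83% left. One reason the excess in alpha stays high is that G goes over to X. With that loss taken away, the same flask ends at an excess of 42.4% instead of 46.8%.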